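The dearomatised triketone ring is opened at two bonds: ring C=O carbon to the ArCH2-bearing carbon, and butyryl-bearing carbon to the enol carbon beside the quaternary centre. The key step makes both in one flask. The trianion of an open-chain keto ester, which already carries the quaternary stereocentre, the prenyl group and the complete aryl-CH2 arm, is C-acylated by 2,2-dimethyl-6-propyl-1,3-dioxin-4-one (a butyrylketene equivalent). The β-diketonate so released closes onto the methyl ester (Dieckmann). The step exploits the 1,3,5-tricarbonyl pattern of that six-membered ring around its non-enolisable C(Me)(prenyl) carbon. The stereocentre comes from an auxiliary-controlled prenylation.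

Key step: step 7

Assumption: the D-valine-derived lithio-enamine in toluene/HMPA is taken to alkylate on the face that gives the R quaternary centre (if the sense is the opposite, the L-auxiliary is used in the same protocol); enolisable compounds are written in one tautomeric form.

Step 1
Reactants: 1 methyl 2-methyl-3-oxobutanoate (racemic); 2 D-valine tert-butyl ester (free base from the commercial hydrochloride)
Product: 3 methyl (2Z)-3-{[(2R)-1-(tert-butoxy)-3-methyl-1-oxobutan-2-yl]amino}-2-methylbut-2-enoate
Conditions: BF3·OEt2 (cat.), toluene, reflux, azeotropic removal of water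
Reagents that add atoms: none
Why: Acid-catalysed condensation of the keto group with the primary amine should give the Z-enamine (a vinylogous carbamate held by an N–H···O=C hydrogen bond); the stereocentre of 1 is erased and that of the auxiliary is untouched.

Step 2
Reactants: 3
Product: 6 methyl (2R)-2-acetyl-2,5-dimethylhex-4-enoate, via lithio-enamine 4 (not isolated), via alkylated imine 5 (not isolated)
Conditions: LiN(iPr)2, toluene, −78 °C; HMPA (1 equiv); prenyl bromide, −78 → −55 °C; then 10% aq citric acid, rt
Reagents that add atoms: prenyl bromide CC(C)=CCBr; water O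
Why: Alkylation of a metallated chiral enamine: lithium is chelated by the nitrogen and the two ester carbonyls, prenyl bromide reacts at its primary carbon (SN2) on the Re face of the planar aza-enolate to set the quaternary centre as R, and mild acid hydrolysis of the imine releases the ketone and the auxiliary.

Step 3
Reactants: 6
Product: 8 methyl (2R)-2-[3-(dimethylamino)propanoyl]-2,5-dimethylhex-4-enoate, via lithium enolate 7 (not isolated)
Conditions: LiN(iPr)2, THF, −78 °C; [CH2=NMe2]I, −78 °C → rt
Reagents that add atoms: dimethylmethyleneiminium iodide C=[N+](C)C.[I-]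
Why: Only the acetyl methyl group can be enolised because the other α-carbon is quaternary, and the lithium enolate is aminomethylated by the preformed iminium salt (Mannich reaction).

Step 4
Reactants: 9 1-(2,4,6-trihydroxyphenyl)butan-1-one
Product: 10 1-(2,6-dihydroxy-4-methoxyphenyl)butan-1-one
Conditions: Me2SO4 (1.05 equiv), K2CO3, acetone, rt
Reagents that add atoms: dimethyl sulfate COS(=O)(=O)OC
Why: Williamson etherification: both ortho-hydroxyls are tied up in hydrogen bonds to the ketone, so the para-hydroxyl is the most acidic and most nucleophilic site.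

Step 5
Reactants: 8; 10
Product: 13 methyl (2R)-2-[3-(3-butanoyl-2,4-dihydroxy-6-methoxyphenyl)propanoyl]-2,5-dimethylhex-4-enoate, via ammonium iodide 11 (not isolated), via vinyl ketone 12 (not isolated)
Conditions: MeI, Et2O, rt, then evaporate; 10 (2 equiv), K2CO3, MeCN–H2O, rt → 40 °C
Reagents that add atoms: none
Why: Hofmann-type E1cB elimination of the quaternised Mannich base should give vinyl ketone 12, to which the phenoxide of 10 adds through its ring carbon (Michael addition, the C-alkylation typical of phloroglucinol phenoxides); the two free ring positions of 10 are equivalent and its excess limits double alkylation.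

Step 6
Reactants: 14 2,2,6-trimethyl-4H-1,3-dioxin-4-one
Product: 16 2,2-dimethyl-6-propyl-4H-1,3-dioxin-4-one, via lithium dienolate 15 (not isolated)
Conditions: LiN(iPr)2, THF–HMPA, −78 °C; EtI, −78 → −30 °C
Reagents that add atoms: ethyl iodide CCI
Why: Vinylogous enolate alkylation: the lithium dienolate of the dioxinone reacts with primary iodides at the γ-carbon, which extends the 6-methyl group to propyl.

Step 7
Reactants: 13; 16
Product: 19 elaphopilosin A, via trilithium trianion 17 (not isolated), via triketo ester enolate 18 (not isolated)
Conditions: LiN(SiMe3)2 (3.1 equiv), THF, −78 → 0 °C; 16 (1.5 equiv), −78 → 50 °C; then 1 M HCl, 0 °C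
Reagents that add atoms: none
Why: Proposed new method: three equivalents of LiN(SiMe3)2 should give trianion 17, because the two ortho-phenoxides make the aryl ketone a vinylogous carboxylate and the other flank of the aliphatic ketone is quaternary, so the third proton can only come from the CH2 next to that ketone; this enolate carbon adds 1,2 to the cyclic, lactone-type carbonyl of 16 and the tetrahedral intermediate collapses with loss of acetone to the β-diketonate 18 (first C–C bond). The central carbon of that diketonate, the one bearing the butyryl group, then attacks the methyl ester on the quaternary carbon in a 6-(enolendo)-exo-trig Dieckmann closure (second C–C bond), and the expelled methoxide deprotonates the very acidic ring, which pulls both reversible acylations to the product. The closest known reactions are the crossed Claisen acylation of ketone polyanions by esters and lactones, the opening of 1,3-dioxin-4-ones by alkoxides, and the Lacey–Dieckmann cyclisation; what is new is a dioxinone serving as 3-oxoacyl donor to an enolate carbon with ring closure in the same flask. No stereocentre is formed, and the existing quaternary centre carries no hydrogen and lies outside both bond-forming events, so it keeps its R configuration. The step needs C- over O-acylation and carbocycle over pyranone: aryl or enol 3-oxohexanoates from O-acylation give the acyl group back by E1cB loss of butyrylketene, and an enol lactone from O-closure is itself an acyl donor toward the diketonate carbon, so the C,C-bonded ring is the only sink.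

Compound list
1 | methyl 2-methyl-3-oxobutanoate (racemic) | CC(=O)C(C)C(=O)OC | starting material
2 | D-valine tert-butyl ester | CC(C)[C@@H](N)C(=O)OC(C)(C)C | starting material
3 | methyl (2Z)-3-{[(2R)-1-(tert-butoxy)-3-methyl-1-oxobutan-2-yl]amino}-2-methylbut-2-enoate | COC(=O)/C(C)=C(C)\N[C@H](C(C)C)C(=O)OC(C)(C)C | intermediate
4 | N-lithio derivative (lithium aza-enolate) of 3 | COC(=O)/C(C)=C(C)\N([Li])[C@H](C(C)C)C(=O)OC(C)(C)C | intermediate
5 | tert-butyl N-[(3R)-3-(methoxycarbonyl)-3,6-dimethylhept-5-en-2-ylidene]-D-valinate (imine of 6 with 2) | COC(=O)[C@](C)(CC=C(C)C)C(C)=N[C@H](C(C)C)C(=O)OC(C)(C)C | intermediate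
6 | methyl (2R)-2-acetyl-2,5-dimethylhex-4-enoate | COC(=O)[C@](C)(CC=C(C)C)C(C)=O | intermediate
7 | lithium enolate of 6 at the acetyl methyl group | COC(=O)[C@](C)(CC=C(C)C)C(=C)O[Li] | intermediate
8 | methyl (2R)-2-[3-(dimethylamino)propanoyl]-2,5-dimethylhex-4-enoate | COC(=O)[C@](C)(CC=C(C)C)C(=O)CCN(C)C | intermediate
9 | 1-(2,4,6-trihydroxyphenyl)butan-1-one | CCCC(=O)c1c(O)cc(O)cc1O | starting material
10 | 1-(2,6-dihydroxy-4-methoxyphenyl)butan-1-one | CCCC(=O)c1c(O)cc(OC)cc1O | intermediate
11 | [(4R)-4-(methoxycarbonyl)-4,7-dimethyl-3-oxooct-6-en-1-yl]trimethylammonium iodide | COC(=O)[C@](C)(CC=C(C)C)C(=O)CC[N+](C)(C)C.[I-] | intermediate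
12 | methyl (2R)-2,5-dimethyl-2-(prop-2-enoyl)hex-4-enoate | COC(=O)[C@](C)(CC=C(C)C)C(=O)C=C | intermediate
13 | methyl (2R)-2-[3-(3-butanoyl-2,4-dihydroxy-6-methoxyphenyl)propanoyl]-2,5-dimethylhex-4-enoate (open keto form; may equilibrate with its cyclic hemiketal) | COC(=O)[C@](C)(CC=C(C)C)C(=O)CCc1c(OC)cc(O)c(C(=O)CCC)c1O | intermediate
14 | 2,2,6-trimethyl-4H-1,3-dioxin-4-one | CC1=CC(=O)OC(C)(C)O1 | starting material
15 | lithium dienolate of 14 (6-methylidene, 4-lithiooxy) | C=C1C=C(O[Li])OC(C)(C)O1 | intermediate
16 | 2,2-dimethyl-6-propyl-4H-1,3-dioxin-4-one | CCCC1=CC(=O)OC(C)(C)O1 | intermediate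
17 | trilithium salt of 13 (two phenoxides and the enolate toward the CH2 group) | COC(=O)[C@](C)(CC=C(C)C)C(O[Li])=CCc1c(OC)cc(O[Li])c(C(=O)CCC)c1O[Li] | intermediate
18 | lithium enolate, as bis-phenoxide, of methyl (2R)-2-[2-(3-butanoyl-2,4-dihydroxy-6-methoxybenzyl)-3,5-dioxooctanoyl]-2,5-dimethylhex-4-enoate (mixture at the new enolisable CH) | COC(=O)[C@](C)(CC=C(C)C)C(=O)C(Cc1c(OC)cc(O[Li])c(C(=O)CCC)c1O[Li])C(=O)C=C(CCC)O[Li] | intermediate
19 | elaphopilosin A, (4R)-2-butanoyl-6-[(3-butanoyl-2,4-dihydroxy-6-methoxyphenyl)methyl]-3,5-dihydroxy-4-methyl-4-(3-methylbut-2-en-1-yl)cyclohexa-2,5-dien-1-one | CCCC(=O)C1=C(O)[C@](C)(CC=C(C)C)C(O)=C(Cc2c(OC)cc(O)c(C(=O)CCC)c2O)C1=O | target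

Total step count: 7. Longest linear sequence: 5 steps (1, 2, 3, 5, 7).

Steps most likely to fail

Step 7 (labelled). The enolate may take a proton from the γ-CH2 of the dioxinone instead of adding to its carbonyl, or enolisation may occur in part at the aryl ketone, so that the cascade stalls before the first C–C bond. The fallback uses known chemistry and sets out from 13. Cyclodehydration of 13 through its hemiketal (pyridinium p-toluenesulfonate cat., toluene, 80 °C, 4 Å molecular sieves) should give the regiodefined cyclic enol ether methyl (2R)-2-(8-butanoyl-7-hydroxy-5-methoxy-4H-chromen-2-yl)-2,5-dimethylhex-4-enoate F1; the double bond can only form toward the CH2 group. Heating F1 with 16 (2.5 equiv) in toluene at 110 °C releases butyrylketene, which adds to the enol ether in a hetero-Diels–Alder reaction (ring carbonyl carbon to the CH carbon) and acylates the remaining phenol, to give the pyranone ketal with an aryl 3-oxohexanoate F2. Treatment with Ba(OH)2 in aqueous MeOH at rt, then dilute acid, should cleave the aryl ester, open the ketal by β-elimination and hydroxide addition to the 4-pyranone, and close the carbocycle by Claisen condensation onto the methyl ester. The sequence comes back at 19, with the two bonds formed in two operations.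

Step 5. O-alkylation, double alkylation of the phenol or polymerisation of the vinyl ketone may outrun the wanted C-alkylation. The fallback reverses the polarity of the one-carbon link and sets out from 10 and 6. Aminomethylation of 10 ([CH2=NMe2]I, MeCN, rt) should give 1-{3-[(dimethylamino)methyl]-2,6-dihydroxy-4-methoxyphenyl}butan-1-one F3. Silylation of the enolate of 6 (LiN(iPr)2, Me3SiCl, THF, −78 °C) should give methyl (2R)-2,5-dimethyl-2-[1-(trimethylsilyloxy)ethenyl]hex-4-enoate F4. Heating F3 with excess F4 in toluene at 110 °C generates the ortho-quinone methide by loss of dimethylamine, and its inverse-demand hetero-Diels–Alder reaction with the silyl enol ether should give the 2-(trimethylsilyloxy)chroman ketal F5. Mild hydrolysis (aq citric acid, THF) opens F5, and the route is rejoined at 13.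

Step 2. Facial selectivity of the enamine alkylation may be poor, or its sense opposite to the one assumed. The fallback replaces asymmetric induction by resolution and sets out from 1. Alkylation with prenyl bromide and K2CO3 in acetone gives racemic methyl 2-acetyl-2,5-dimethylhex-4-enoate F6, and preparative chromatography on a chiral stationary phase (supercritical CO2/MeOH) delivers the R enantiomer, which is 6.

Further compounds
F1 | step 7 | methyl (2R)-2-(8-butanoyl-7-hydroxy-5-methoxy-4H-chromen-2-yl)-2,5-dimethylhex-4-enoate | COC(=O)[C@](C)(CC=C(C)C)C1=CCc2c(OC)cc(O)c(C(=O)CCC)c2O1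
F2 | step 7 | hetero-Diels–Alder adduct of F1 with butyrylketene (2-propyl-4-oxo-dihydropyrano[2,3-b]chromene ketal, mixture at the two ring-fusion carbons) carrying a 3-oxohexanoyl ester on the remaining phenol | COC(=O)[C@](C)(CC=C(C)C)C12OC(CCC)=CC(=O)C1Cc1c(OC)cc(OC(=O)CC(=O)CCC)c(C(=O)CCC)c1O2
F3 | step 5 | 1-{3-[(dimethylamino)methyl]-2,6-dihydroxy-4-methoxyphenyl}butan-1-one | CCCC(=O)c1c(O)cc(OC)c(CN(C)C)c1O
F4 | step 5 | methyl (2R)-2,5-dimethyl-2-[1-(trimethylsilyloxy)ethenyl]hex-4-enoate | COC(=O)[C@](C)(CC=C(C)C)C(=C)O[Si](C)(C)C
F5 | step 5 | methyl (2R)-2-[8-butanoyl-7-hydroxy-5-methoxy-2-(trimethylsilyloxy)chroman-2-yl]-2,5-dimethylhex-4-enoate (mixture at the ketal carbon) | COC(=O)[C@](C)(CC=C(C)C)C1(O[Si](C)(C)C)CCc2c(OC)cc(O)c(C(=O)CCC)c2O1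
F6 | step 2 | methyl 2-acetyl-2,5-dimethylhex-4-enoate (racemic) | COC(=O)C(C)(CC=C(C)C)C(C)=O
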